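No rate constant is given for this flask, so I begin with the one number the charge gives exactly: the partner allowance, the coupling partner charged as a percentage of both substrates together, assuming each product takes one partner, is 110%.

| setting | epsilon | delta | flask |
|---|---|---|---|
| left-handed substrate | 0.20 M | 0.10 M | 0.20 M |
| right-handed substrate | 0.20 M | 0.10 M | 0.20 M |
| coupling partner | 2.2 equiv | 2.2 equiv | 2.20 equiv |
| free catalyst | 0.93 mol% | 0.93 mol% | 0.93 mol% |
| racemization catalyst | 0.5 mol% | 0.5 mol% | 0.5 mol% |
| remark | the very flask that is asked about, followed so far | run made earlier |  |
| time |  |  | 15 d |

| run | time / d | left-handed product / % | left-handed substrate / % |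
|---|---|---|---|
| epsilon | 3.00 | 31 | 23 |
| epsilon | 4.00 | 34 | 24 |
| delta | 4.00 | 17 | 37 |
| delta | 5.00 | 18 | 33 |
| delta | 6.00 | 21 | 34 |
| delta | 8.00 | 22 | 30 |
| delta | 10.0 | 25 | 28 |

(scatter of a reading: 1.5 percentage points)

- free catalyst is single-handed; left-handed substrate and right-handed substrate are mirror images of each other, charged as a racemate, each of them at the stated concentration
- the earlier runs were read with a standard deviation of 1.5 percentage points

1. the moment within 15 d at which there is most left-handed product
2. the amount of left-handed product, in percent of the left-handed substrate and right-handed substrate together charged, at that time
3. the first time at which left-handed product reaches 14%, in the same percent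

I ask of each given number how far the outcome moves if it is off. As a ceiling on product, the partner charge does not bind, because the allowance stands above the 100% of substrate, which makes the substrates the limiting reagent by charge. The racemization loading matters already in the readings, since left-handed product plus left-handed substrate in epsilon reads 58.0%, above the 50% that was charged as left-handed substrate. The late rate matters too and is poorly read: epsilon rises 3 points in its last interval, with a scatter of 1.5 points on each reading. Held to the end, that rate gives 67.0%, which is my own high figure, not the forecast's, since the first 3.00 d of epsilon gave 31%, on average faster than that late rate, so the rise is already slowing in these readings.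

The forecast gives 47% at 15 d, on the ground that “Neither run shows product loss”, and on a separate ground, an early rate of about 20 %/d, it puts 14% at 0.7 d.

The flask gives 45.2% at 15.0 d, and it reaches 14% at 0.469 d.

    coupling partner + free catalyst + left-handed substrate → free catalyst + left-handed product (k = 52.0 M⁻² h⁻¹)
    2 free catalyst ⇌ resting dimer (K = 28000 M⁻¹, k = 17.0 M⁻¹ h⁻¹)
    coupling partner + free catalyst + right-handed substrate → free catalyst + right-handed product (k = 20.0 M⁻² h⁻¹)
    left-handed substrate + racemization catalyst ⇌ right-handed substrate + racemization catalyst, rate k4*[racemization catalyst]*[left-handed substrate] forward; the back reaction follows from the equilibrium constant (k = 12.0 M⁻¹ h⁻¹)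

At the best time it also holds 20.1% of right-handed product, and with 41% of the coupling partner left, the flask has spent 64.9% of its allowance, while the two products together stand at 65.3%. The neighbour flask with 0.550 equiv of coupling partner has an allowance of 27.5%, and with 25% of that partner left it has spent 20.6%, ending with 14.8% of left-handed product and 5.91% of right-handed product.

(Readings and results were generated by integration with constants of no real substance, noise included.)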